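The synthesis rests on disconnecting the C4–C4a bond of ring C. Halogen–magnesium exchange of an aryl iodide at C4a and attack of the arylmagnesium on a tethered N-methoxy-N-methylamide close ring C and create the ketone in one operation, leaving C2 untouched. The step exploits that in ring A the chain-bearing C6 lies para to C8a, the carbon carrying O1: C4a and C8 are equivalent in the phenol, so mono-iodination and ring closure can only give the 6-substituted flavanone. The precursor is an (S)-3-aryloxy-3-arylpropanoic Weinreb amide, obtained by Mitsunobu inversion of an (R)-carbinol with a 2-iodophenol that already carries the citronellal-derived dienyl chain; all three phenols are MOM ethers.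

Key step: step 12

Remark: (S)-citronellal of high enantiomeric purity is assumed, since its purity fixes the configuration at C3''; the ring B phenol is carried as a MOM ether like the ring A phenols, so that no basic fluoride step is needed on the flavanone.

Step 1
Reactants: 1 phloroglucinol
Product: 2 3,5-bis(methoxymethoxy)phenol
Conditions: MOMCl (2.0 equiv), i-Pr2NEt (2.2 equiv), DMF, 0 °C → rt
Reagents that add atoms: chloromethyl methyl ether, COCCl
Why: Williamson-type O-alkylation of the phenols with an α-chloro ether should stop mainly at the bis-ether when two equivalents are used, and the mono- and tris-ethers of this statistical protection are separable by chromatography.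

Step 2
Reactants: 2 3,5-bis(methoxymethoxy)phenol
Product: 3 [3,5-bis(methoxymethoxy)phenoxy]triisopropylsilane
Conditions: TIPSCl, imidazole, DMF, rt
Reagents that add atoms: triisopropylsilyl chloride, CC(C)[Si](Cl)(C(C)C)C(C)C
Why: Silylation of the remaining phenol masks the future O1 with a bulky group that resists n-BuLi and does not compete with the MOM ethers as a directing group.

Step 3
Reactants: 3 [3,5-bis(methoxymethoxy)phenoxy]triisopropylsilane; 4 (S)-citronellal
Product: 6 (1RS,3S)-1-[2,6-bis(methoxymethoxy)-4-(triisopropylsilyloxy)phenyl]-3,7-dimethyloct-6-en-1-ol, via aryllithium 5 (not isolated)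
Conditions: n-BuLi (1.1 equiv), THF, 0 °C; then 4, −78 → 0 °C; H2O
Reagents that add atoms: none
Why: Directed ortho-metalation removes the proton flanked by the two MOM ethers (cooperative chelation, with the bulky silyl ether shielding its own neighbours), and 1,2-addition of aryllithium 5 to the aldehyde forms the aryl–C1'' bond; the new carbinol centre is left uncontrolled because step 4 removes it, and the citronellal stereocentre (future C3'') is not touched.

Step 4
Reactants: 6 (1RS,3S)-1-[2,6-bis(methoxymethoxy)-4-(triisopropylsilyloxy)phenyl]-3,7-dimethyloct-6-en-1-ol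
Product: 8 {4-[(1E,3S)-3,7-dimethylocta-1,6-dien-1-yl]-3,5-bis(methoxymethoxy)phenoxy}triisopropylsilane, via sulfamate ester 7 (not isolated)
Conditions: Burgess reagent (1.5 equiv), toluene, rt → 60 °C
Reagents that add atoms: none
Why: Burgess dehydration proceeds through sulfamate 7 by syn-elimination under neutral conditions, so no free benzylic cation can be trapped by the C6''=C7'' alkene or by a MOM group; only C2'' carries β-hydrogens, and the (E)-alkene is strongly preferred beside the 2,6-disubstituted ring.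

Step 5
Reactants: 8 {4-[(1E,3S)-3,7-dimethylocta-1,6-dien-1-yl]-3,5-bis(methoxymethoxy)phenoxy}triisopropylsilane
Product: 9 4-[(1E,3S)-3,7-dimethylocta-1,6-dien-1-yl]-3,5-bis(methoxymethoxy)phenol
Conditions: TBAF (1.1 equiv), THF, 0 °C; aq NH4Cl
Reagents that add atoms: none
Why: Fluoride-induced cleavage of the aryl silyl ether (desilylation) frees O1 alone, since MOM ethers and alkenes are inert to TBAF.

Step 6
Reactants: 9 4-[(1E,3S)-3,7-dimethylocta-1,6-dien-1-yl]-3,5-bis(methoxymethoxy)phenol
Product: 10 4-[(1E,3S)-3,7-dimethylocta-1,6-dien-1-yl]-2-iodo-3,5-bis(methoxymethoxy)phenol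
Conditions: iodine (1.0 equiv), NaHCO3, THF/H2O, 0 °C
Reagents that add atoms: iodine, [I][I]
Why: Electrophilic aromatic iodination of the phenoxide occurs ortho to O1, where both positions are equivalent because the chain sits para to O1, and the trioxygenated ring is far more nucleophilic than the twisted styrene or the trisubstituted alkene, so one equivalent of iodine at 0 °C should give the mono-iodide.

Step 7
Reactants: 11 4-hydroxyacetophenone
Product: 12 1-[4-(methoxymethoxy)phenyl]ethan-1-one
Conditions: MOMCl, i-Pr2NEt, CH2Cl2, 0 °C → rt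
Reagents that add atoms: chloromethyl methyl ether, COCCl
Why: MOM protection (O-alkylation with an α-chloro ether) gives ring B the same base-stable acetal as ring A, so that one final step can free all three phenols.

Step 8
Reactants: 12 1-[4-(methoxymethoxy)phenyl]ethan-1-one
Product: 13 ethyl 3-[4-(methoxymethoxy)phenyl]-3-oxopropanoate
Conditions: NaH (2.5 equiv), (EtO)2CO (3 equiv), THF, reflux; AcOH
Reagents that add atoms: diethyl carbonate, CCOC(=O)OCC
Why: Crossed Claisen condensation of the ketone enolate with non-enolisable diethyl carbonate is driven to completion by deprotonation of the β-keto ester, and the MOM ether is stable to NaH.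

Step 9
Reactants: 13 ethyl 3-[4-(methoxymethoxy)phenyl]-3-oxopropanoate
Product: 14 ethyl (3R)-3-hydroxy-3-[4-(methoxymethoxy)phenyl]propanoate
Conditions: RuCl(p-cymene)[(R,R)-TsDPEN] (1 mol %), HCO2H/Et3N (5:2), CH2Cl2, 30 °C
Reagents that add atoms: none
Why: Noyori–Ikariya asymmetric transfer hydrogenation reduces the aryl ketone through an outer-sphere six-membered transition state in which the aryl group faces the cymene ligand, so the (R,R)-ligand should deliver hydride to the Si face and set the (R)-carbinol, by analogy with acetophenone.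

Step 10
Reactants: 14 ethyl (3R)-3-hydroxy-3-[4-(methoxymethoxy)phenyl]propanoate
Product: 15 (3R)-3-hydroxy-N-methoxy-3-[4-(methoxymethoxy)phenyl]-N-methylpropanamide
Conditions: MeNHOMe·HCl (2.5 equiv), i-PrMgCl (6 equiv), THF, −20 → 0 °C; aq NH4Cl
Reagents that add atoms: N,O-dimethylhydroxylamine hydrochloride, CNOC.Cl
Why: Aminolysis of the ester by the chloromagnesium amide made from N,O-dimethylhydroxylamine hydrochloride and i-PrMgCl (Weinreb amide formation) proceeds at low temperature with the carbinol held as its magnesium alkoxide, so the stereocentre is not affected.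

Step 11
Reactants: 10 4-[(1E,3S)-3,7-dimethylocta-1,6-dien-1-yl]-2-iodo-3,5-bis(methoxymethoxy)phenol; 15 (3R)-3-hydroxy-N-methoxy-3-[4-(methoxymethoxy)phenyl]-N-methylpropanamide
Product: 16 (3S)-3-{4-[(1E,3S)-3,7-dimethylocta-1,6-dien-1-yl]-2-iodo-3,5-bis(methoxymethoxy)phenoxy}-N-methoxy-3-[4-(methoxymethoxy)phenyl]-N-methylpropanamide
Conditions: PPh3 (1.5 equiv), DIAD (1.5 equiv), toluene, 0 °C → rt
Reagents that add atoms: none
Why: Mitsunobu etherification, in which the acidic 2-iodophenol displaces the oxyphosphonium of the carbinol by SN2 with inversion, turns the (R)-alcohol into the (S)-aryl ether that becomes C2, while toluene and low temperature disfavour ionisation and elimination of the activated benzylic carbinol.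

Step 12
Reactants: 16 (3S)-3-{4-[(1E,3S)-3,7-dimethylocta-1,6-dien-1-yl]-2-iodo-3,5-bis(methoxymethoxy)phenoxy}-N-methoxy-3-[4-(methoxymethoxy)phenyl]-N-methylpropanamide
Product: 19 (2S)-6-[(1E,3S)-3,7-dimethylocta-1,6-dien-1-yl]-5,7-bis(methoxymethoxy)-2-[4-(methoxymethoxy)phenyl]-2,3-dihydro-4H-chromen-4-one, via arylmagnesium chloride 17 (not isolated), via magnesium hemiaminal chelate 18 (not isolated)
Conditions: i-PrMgCl·LiCl (1.2 equiv), THF, −40 → −10 °C; then AcOH in THF, −78 °C; pH 7 buffer
Reagents that add atoms: none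
Why: Iodine–magnesium exchange at C4a, helped by the two flanking oxygen substituents (the C5 MOM ether and O1), gives arylmagnesium 17, whose carbanion adds to the tethered N-methoxy-N-methylamide carbonyl to form C4–C4a; the chelated adduct 18 persists until the cold acetic acid quench releases the ketone. The closest known reaction type is the Parham cyclisation of 2-haloaryl ethers of β-hydroxy amides to chroman-4-ones. Ring C closes in a 6-exo-trig mode. No lasting stereocentre is formed (the C4 centre of 18 disappears on collapse), and C2 keeps its (S) configuration because no ketone enolate ever exists in a basic medium, so the retro-oxa-Michael opening of ring C cannot start. The step needs exchange and intramolecular acylation to outrun deprotonation next to the amide (which would expel the aryloxide) and addition of i-PrMgCl to the amide; the weakly basic Grignard reagent, the low temperature and the short tether should secure this. Regiochemistry is not in question, since iodine sits on C4a and the equivalence of C4a and C8 in phenol 9 left no isomeric iodide to form.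

Step 13
Reactants: 19 (2S)-6-[(1E,3S)-3,7-dimethylocta-1,6-dien-1-yl]-5,7-bis(methoxymethoxy)-2-[4-(methoxymethoxy)phenyl]-2,3-dihydro-4H-chromen-4-one
Product: 20 (2S)-6-[(1E,3S)-3,7-dimethylocta-1,6-dien-1-yl]-5,7-dihydroxy-2-(4-hydroxyphenyl)-2,3-dihydro-4H-chromen-4-one (CNP0150993.1)
Conditions: ZnBr2 (3 equiv), n-PrSH (6 equiv), CH2Cl2, 0 °C
Reagents that add atoms: none
Why: ZnBr2-assisted thiolysis of the three MOM acetals (Lewis acid activation, capture of the methoxymethyl cation by the soft thiol) is fast at 0 °C and involves neither strong Brønsted acid, which would cyclise the dienyl chain onto the freed ortho-phenols, nor base, which would open ring C and racemise C2.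

Compound list
1 | phloroglucinol | Oc1cc(O)cc(O)c1 | starting material
2 | 3,5-bis(methoxymethoxy)phenol | COCOc1cc(O)cc(OCOC)c1 | intermediate
3 | [3,5-bis(methoxymethoxy)phenoxy]triisopropylsilane | COCOc1cc(OCOC)cc(O[Si](C(C)C)(C(C)C)C(C)C)c1 | intermediate
4 | (S)-citronellal | CC(C)=CCC[C@H](C)CC=O | starting material
5 | [2,6-bis(methoxymethoxy)-4-(triisopropylsilyloxy)phenyl]lithium | [Li]c1c(OCOC)cc(O[Si](C(C)C)(C(C)C)C(C)C)cc1OCOC | intermediate (not isolated)
6 | (1RS,3S)-1-[2,6-bis(methoxymethoxy)-4-(triisopropylsilyloxy)phenyl]-3,7-dimethyloct-6-en-1-ol (C1 epimers) | CC(C)=CCC[C@H](C)CC(O)c1c(OCOC)cc(O[Si](C(C)C)(C(C)C)C(C)C)cc1OCOC | intermediate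
7 | triethylammonium N-(methoxycarbonyl)sulfamate ester of 6 | CC(C)=CCC[C@H](C)CC(OS(=O)(=O)[N-]C(=O)OC)c1c(OCOC)cc(O[Si](C(C)C)(C(C)C)C(C)C)cc1OCOC.CC[NH+](CC)CC | intermediate (not isolated)
8 | {4-[(1E,3S)-3,7-dimethylocta-1,6-dien-1-yl]-3,5-bis(methoxymethoxy)phenoxy}triisopropylsilane | CC(C)=CCC[C@H](C)/C=C/c1c(OCOC)cc(O[Si](C(C)C)(C(C)C)C(C)C)cc1OCOC | intermediate
9 | 4-[(1E,3S)-3,7-dimethylocta-1,6-dien-1-yl]-3,5-bis(methoxymethoxy)phenol | CC(C)=CCC[C@H](C)/C=C/c1c(OCOC)cc(O)cc1OCOC | intermediate
10 | 4-[(1E,3S)-3,7-dimethylocta-1,6-dien-1-yl]-2-iodo-3,5-bis(methoxymethoxy)phenol | CC(C)=CCC[C@H](C)/C=C/c1c(OCOC)cc(O)c(I)c1OCOC | intermediate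
11 | 4-hydroxyacetophenone | CC(=O)c1ccc(O)cc1 | starting material
12 | 1-[4-(methoxymethoxy)phenyl]ethan-1-one | CC(=O)c1ccc(OCOC)cc1 | intermediate
13 | ethyl 3-[4-(methoxymethoxy)phenyl]-3-oxopropanoate | CCOC(=O)CC(=O)c1ccc(OCOC)cc1 | intermediate
14 | ethyl (3R)-3-hydroxy-3-[4-(methoxymethoxy)phenyl]propanoate | O[C@H](CC(=O)OCC)c1ccc(OCOC)cc1 | intermediate
15 | (3R)-3-hydroxy-N-methoxy-3-[4-(methoxymethoxy)phenyl]-N-methylpropanamide | O[C@H](CC(=O)N(C)OC)c1ccc(OCOC)cc1 | intermediate
16 | (3S)-3-{4-[(1E,3S)-3,7-dimethylocta-1,6-dien-1-yl]-2-iodo-3,5-bis(methoxymethoxy)phenoxy}-N-methoxy-3-[4-(methoxymethoxy)phenyl]-N-methylpropanamide | CC(C)=CCC[C@H](C)/C=C/c1c(OCOC)cc(O[C@@H](CC(=O)N(C)OC)c2ccc(OCOC)cc2)c(I)c1OCOC | intermediate (precursor of the key step)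
17 | arylmagnesium chloride from 16 (magnesium on C4a) | CC(C)=CCC[C@H](C)/C=C/c1c(OCOC)cc(O[C@@H](CC(=O)N(C)OC)c2ccc(OCOC)cc2)c([Mg]Cl)c1OCOC | intermediate (not isolated)
18 | chloromagnesium alkoxide of the cyclic C4 N-methoxy-N-methyl hemiaminal (chelate, C4 epimers) | CC(C)=CCC[C@H](C)/C=C/c1c(OCOC)cc2c(c1OCOC)C(O[Mg]Cl)(N(C)OC)C[C@@H](c1ccc(OCOC)cc1)O2 | intermediate (not isolated)
19 | (2S)-6-[(1E,3S)-3,7-dimethylocta-1,6-dien-1-yl]-5,7-bis(methoxymethoxy)-2-[4-(methoxymethoxy)phenyl]-2,3-dihydro-4H-chromen-4-one | CC(C)=CCC[C@H](C)/C=C/c1c(OCOC)cc2c(c1OCOC)C(=O)C[C@@H](c1ccc(OCOC)cc1)O2 | intermediate (product of the key step)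
20 | (2S)-6-[(1E,3S)-3,7-dimethylocta-1,6-dien-1-yl]-5,7-dihydroxy-2-(4-hydroxyphenyl)-2,3-dihydro-4H-chromen-4-one | CC(C)=CCC[C@H](C)/C=C/c1c(O)cc2c(c1O)C(=O)C[C@@H](c1ccc(O)cc1)O2 | target

Total step count: 13.
Longest linear sequence: 9 steps (steps 1–6 and 11–13, from phloroglucinol); the ring B branch (steps 7–10) joins at step 11.

Steps most likely to fail

Step 12. The iodine–magnesium exchange on the very electron-rich ring may be slow. That would leave time for deprotonation next to the amide with loss of the aryloxide, or for addition of the isopropyl Grignard reagent to the amide. The fallback keeps the C4–C4a bond but makes it under non-basic conditions. Setting out from 16, DIBAL-H (THF, −78 °C) would reduce the Weinreb amide to the aldehyde (3S)-3-{4-[(1E,3S)-3,7-dimethylocta-1,6-dien-1-yl]-2-iodo-3,5-bis(methoxymethoxy)phenoxy}-3-[4-(methoxymethoxy)phenyl]propanal F1, used without chromatography. An intramolecular Nozaki–Hiyama–Kishi coupling of the aryl iodide with the aldehyde (CrCl2, catalytic NiCl2, DMF, rt) would then close ring C at the alcohol level and give the flavan-4-ol (2S,4RS)-6-[(1E,3S)-3,7-dimethylocta-1,6-dien-1-yl]-5,7-bis(methoxymethoxy)-2-[4-(methoxymethoxy)phenyl]-3,4-dihydro-2H-chromen-4-ol F2. Oxidation with Dess–Martin periodinane (NaHCO3, CH2Cl2) comes back to the route at 19.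

Step 11. Base-induced 1,2-elimination of the activated carbinol towards the cinnamoyl amide may compete with substitution, and partial ionisation at the alkoxy-substituted benzylic carbon would erode the inversion. The fallback moves the etherification to a carbinol that has no acidifying carbonyl group. Setting out from 14, LiBH4 (THF, 0 °C → rt) would give (1R)-1-[4-(methoxymethoxy)phenyl]propane-1,3-diol F3. TBSCl and imidazole (CH2Cl2, 0 °C) would silylate the primary hydroxyl selectively to (1R)-3-[(tert-butyldimethylsilyl)oxy]-1-[4-(methoxymethoxy)phenyl]propan-1-ol F4. Mitsunobu reaction of F4 with 10 (PPh3, DIAD, toluene, 0 °C) would give, with inversion, tert-butyl[(3S)-3-{4-[(1E,3S)-3,7-dimethylocta-1,6-dien-1-yl]-2-iodo-3,5-bis(methoxymethoxy)phenoxy}-3-[4-(methoxymethoxy)phenyl]propoxy]dimethylsilane F5. TBAF (THF, 0 °C) would free (3S)-3-{4-[(1E,3S)-3,7-dimethylocta-1,6-dien-1-yl]-2-iodo-3,5-bis(methoxymethoxy)phenoxy}-3-[4-(methoxymethoxy)phenyl]propan-1-ol F6. TEMPO with PhI(OAc)2 (MeCN/H2O) would oxidise it to (3S)-3-{4-[(1E,3S)-3,7-dimethylocta-1,6-dien-1-yl]-2-iodo-3,5-bis(methoxymethoxy)phenoxy}-3-[4-(methoxymethoxy)phenyl]propanoic acid F7. Amide coupling (EDC·HCl, HOBt, MeNHOMe·HCl, i-Pr2NEt, CH2Cl2) comes back to the route at 16.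

Step 13. Once the phenols that flank the chain are free, acid-triggered cyclisation or hydration of the dienyl side chain may set in before all three acetals are cleaved. The fallback replaces acetal cleavage by an acetal-to-silyl exchange followed by buffered desilylation. Setting out from 19, TESOTf and 2,2'-bipyridyl (CH2Cl2, 0 °C) would convert each aryl MOM ether under non-acidic conditions into a silyl ether, giving (2S)-6-[(1E,3S)-3,7-dimethylocta-1,6-dien-1-yl]-5,7-bis(triethylsilyloxy)-2-[4-(triethylsilyloxy)phenyl]-2,3-dihydro-4H-chromen-4-one F8. TBAF buffered with acetic acid (THF, 0 °C) would remove the three silyl groups and come back to the route at 20.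

Further compounds
F1 | step 12 | (3S)-3-{4-[(1E,3S)-3,7-dimethylocta-1,6-dien-1-yl]-2-iodo-3,5-bis(methoxymethoxy)phenoxy}-3-[4-(methoxymethoxy)phenyl]propanal | CC(C)=CCC[C@H](C)/C=C/c1c(OCOC)cc(O[C@@H](CC=O)c2ccc(OCOC)cc2)c(I)c1OCOC
F2 | step 12 | (2S,4RS)-6-[(1E,3S)-3,7-dimethylocta-1,6-dien-1-yl]-5,7-bis(methoxymethoxy)-2-[4-(methoxymethoxy)phenyl]-3,4-dihydro-2H-chromen-4-ol | CC(C)=CCC[C@H](C)/C=C/c1c(OCOC)cc2c(c1OCOC)C(O)C[C@@H](c1ccc(OCOC)cc1)O2
F3 | step 11 | (1R)-1-[4-(methoxymethoxy)phenyl]propane-1,3-diol | O[C@H](CCO)c1ccc(OCOC)cc1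
F4 | step 11 | (1R)-3-[(tert-butyldimethylsilyl)oxy]-1-[4-(methoxymethoxy)phenyl]propan-1-ol | O[C@H](CCO[Si](C)(C)C(C)(C)C)c1ccc(OCOC)cc1
F5 | step 11 | tert-butyl[(3S)-3-{4-[(1E,3S)-3,7-dimethylocta-1,6-dien-1-yl]-2-iodo-3,5-bis(methoxymethoxy)phenoxy}-3-[4-(methoxymethoxy)phenyl]propoxy]dimethylsilane | CC(C)=CCC[C@H](C)/C=C/c1c(OCOC)cc(O[C@@H](CCO[Si](C)(C)C(C)(C)C)c2ccc(OCOC)cc2)c(I)c1OCOC
F6 | step 11 | (3S)-3-{4-[(1E,3S)-3,7-dimethylocta-1,6-dien-1-yl]-2-iodo-3,5-bis(methoxymethoxy)phenoxy}-3-[4-(methoxymethoxy)phenyl]propan-1-ol | CC(C)=CCC[C@H](C)/C=C/c1c(OCOC)cc(O[C@@H](CCO)c2ccc(OCOC)cc2)c(I)c1OCOC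
F7 | step 11 | (3S)-3-{4-[(1E,3S)-3,7-dimethylocta-1,6-dien-1-yl]-2-iodo-3,5-bis(methoxymethoxy)phenoxy}-3-[4-(methoxymethoxy)phenyl]propanoic acid | CC(C)=CCC[C@H](C)/C=C/c1c(OCOC)cc(O[C@@H](CC(=O)O)c2ccc(OCOC)cc2)c(I)c1OCOC
F8 | step 13 | (2S)-6-[(1E,3S)-3,7-dimethylocta-1,6-dien-1-yl]-5,7-bis(triethylsilyloxy)-2-[4-(triethylsilyloxy)phenyl]-2,3-dihydro-4H-chromen-4-one | CC(C)=CCC[C@H](C)/C=C/c1c(O[Si](CC)(CC)CC)cc2c(c1O[Si](CC)(CC)CC)C(=O)C[C@@H](c1ccc(O[Si](CC)(CC)CC)cc1)O2
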